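The route rests on one disconnection: the piperidine ring (N1, C2, C3, C4, C4a, C8a) is grown from the pyrrolidine ring of a cis-octahydroindole that carries a 1-hydroxyethyl group at C2. Activation of this carbinol lets nitrogen displace oxygen to a fused aziridinium ion, which trifluoroacetate reopens at the ring carbon. N and O thereby change places, each with inversion, so the step exploits the vicinal N1–C2/C3–O relationship of that ring and turns a syn amino alcohol into the cis C2-methyl/C3-oxygen pair in one operation. The precursor arises from a catalytic asymmetric conjugate addition of the side chain to cyclohexenone, lactam annulation, hydrogenation and exo-selective alkylation of the lactam carbon.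

Key step: step 9

Remark: decahydroquinoline numbering is used for the target and the ring-expanded compounds, indole numbering for the octahydroindoles; TBS = tert-butyldimethylsilyl; the ligand enantiomer in step 3 is the one that leads to the (S)-configured adduct and is to be fixed on a model alkene.

Step 1
Reactants: 1 (R)-2-propyloxirane; 2 allylmagnesium bromide
Product: 3 (R)-oct-1-en-5-ol
Conditions: CuBr·SMe2 (5 mol%), THF, −40 → 0 °C; aq NH4Cl
Reagents that add atoms: none
Why: Copper-catalysed SN2 opening of the terminal epoxide by the allyl Grignard reagent occurs at the unsubstituted carbon, so the (R)-carbinol centre (later C5' of the side chain) is taken unchanged from the epoxide.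

Step 2
Reactants: 3 (R)-oct-1-en-5-ol
Product: 4 (R)-tert-butyldimethyl(oct-1-en-5-yloxy)silane
Conditions: TBSCl, imidazole, DMF, rt
Reagents that add atoms: tert-butyldimethylsilyl chloride, CC(C)(C)[Si](C)(C)Cl
Why: Standard silylation of a secondary alcohol gives an ether that should withstand the organometallic, hydrogenation and basic steps and fall in the last acidic step.

Step 3
Reactants: 4 (R)-tert-butyldimethyl(oct-1-en-5-yloxy)silane; 5 cyclohex-2-en-1-one
Product: 7 tert-butyldimethyl{[(R)-8-[(S)-3-(trimethylsilyloxy)cyclohex-2-en-1-yl]octan-4-yl]oxy}silane, via alkylzirconocene chloride 6 (not isolated)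
Conditions: Cp2Zr(H)Cl, CH2Cl2, rt; then (CuOTf)2·C6H6 (5 mol%), BINOL-derived phosphoramidite ligand with a bis(1-phenylethyl)amino group (10 mol%), 5, Me3SiCl, t-BuOMe, rt; non-aqueous work-up
Reagents that add atoms: chlorotrimethylsilane, C[Si](C)(C)Cl
Why: Hydrozirconation places zirconium on the terminal carbon, the monovalent-copper/phosphoramidite-catalysed asymmetric conjugate addition of the alkylzirconocene to the enone should set the ring stereocentre (later C5) as (S) by catalyst control, and Me3SiCl traps the enolate regiospecifically as its silyl enol ether.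

Step 4
Reactants: 7 silyl enol ether from step 3; 8 ethyl bromoacetate
Product: 10 ethyl 2-[(1R,2S)-2-[(R)-5-(tert-butyldimethylsilyloxy)octyl]-6-oxocyclohexyl]acetate, via lithium enolate 9 (not isolated)
Conditions: MeLi, THF, 0 °C; then 8, DMPU, −78 → −20 °C
Reagents that add atoms: none
Why: Methyllithium cleaves the silyl enol ether to the regiodefined lithium enolate, which the reactive α-bromo ester alkylates trans to the neighbouring side chain (enolate alkylation), the configuration at this carbon being erased again in step 5.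

Step 5
Reactants: 10 keto ester from step 4; 11 benzylamine
Product: 12 (S)-1-benzyl-4-[(R)-5-(tert-butyldimethylsilyloxy)octyl]-1,3,4,5,6,7-hexahydro-2H-indol-2-one
Conditions: PPTS (cat.), toluene, reflux, Dean–Stark trap
Reagents that add atoms: none
Why: Condensation of the γ-keto ester with the primary amine followed by lactamisation (enamine formation and aminolysis) should give, under acid-equilibrating conditions, the tetrasubstituted ring-fusion enamide in which C3a and C7a are both sp2.

Step 6
Reactants: 12 enamide lactam from step 5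
Product: 13 (3aS,4S,7aR)-1-benzyl-4-[(R)-5-(tert-butyldimethylsilyloxy)octyl]octahydro-2H-indol-2-one
Conditions: H2 (30 bar), 10% Pd/C, EtOH, rt
Reagents that add atoms: none
Why: Heterogeneous syn hydrogenation of the tetrasubstituted enamide from the face opposite the C4 side chain (held pseudoaxial by allylic strain) should place H3a and H7a cis to H4 and so give the all-cis, cis-fused lactam.

Step 7
Reactants: 13 cis-fused lactam from step 6; 14 ethyl vinyl ether
Product: 18 1-[(2S,3aS,4S,7aR)-1-benzyl-4-[(R)-5-(tert-butyldimethylsilyloxy)octyl]octahydro-1H-indol-2-yl]ethan-1-one, via 1-ethoxyvinylmagnesium bromide 15 (not isolated), via silylated hemiaminal 16 (not isolated), via enol ether amine 17 (not isolated)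
Conditions: 13, IrCl(CO)(PPh3)2 (1 mol%), (Me2SiH)2O, toluene, rt; separately 14, t-BuLi, THF, −78 → 0 °C, then MgBr2·OEt2; combine at −78 °C → rt; 1 M aq HCl, 0 °C; aq NaHCO3
Reagents that add atoms: water, O
Why: Iridium-catalysed hydrosilylation stops at the N,O-silyl acetal, whose iminium ion is attacked by the α-alkoxyvinyl Grignard reagent on the convex face of the cis-fused bicycle (reductive alkylation of a tertiary lactam), which sets C2 as (S) with its substituent cis to H3a and H7a, and mild acid unmasks the methyl ketone.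

Step 8
Reactants: 18 amino ketone from step 7
Product: 19 (S)-1-[(2S,3aS,4S,7aR)-1-benzyl-4-[(R)-5-(tert-butyldimethylsilyloxy)octyl]octahydro-1H-indol-2-yl]ethan-1-ol
Conditions: NaBH4, MeOH, −40 °C
Reagents that add atoms: none
Why: Non-chelating borohydride reduction of the α-(dialkylamino) ketone follows the Felkin–Anh model with nitrogen anti to the incoming hydride and should give the syn (S,S) amino alcohol.

Step 9
Reactants: 19 syn amino alcohol from step 8
Product: 23 (2R,3R,4aS,5S,8aR)-1-benzyl-5-[(R)-5-(tert-butyldimethylsilyloxy)octyl]-2-methyldecahydroquinolin-3-ol, via pyrrolidine trifluoroacetate 20 (not isolated), via aziridinium trifluoroacetate 21 (not isolated), via piperidine trifluoroacetate 22 (not isolated)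
Conditions: (CF3CO)2O, THF, −78 °C → rt; Et3N, 100 °C (sealed tube); then 2.5 M aq NaOH, rt
Reagents that add atoms: trifluoroacetic anhydride, O=C(OC(=O)C(F)(F)F)C(F)(F)F (at most one oxygen atom, delivered through the trifluoroacetate ion)
Why: O-Trifluoroacetylation of 19 turns the carbinol oxygen into a leaving group, and the tertiary amine displaces it intramolecularly (3-exo-tet closure, inversion at the carbinol carbon) to give the fused aziridinium ion 21. Trifluoroacetate then reopens 21 at the former pyrrolidine C2 by SN2 attack with inversion, which cleaves the N–C2 bond and enlarges the five-membered nitrogen ring to the six-membered ring N1–C2–C3–C4–C4a–C8a; the closest known reaction type is the aziridinium-mediated ring expansion of N-alkyl prolinols to 3-hydroxypiperidines with trifluoroacetic anhydride and triethylamine. The only ring closed is the transient aziridinium, the piperidine arising by its opening. No stereocentre is made from scratch: the (S)-carbinol carbon becomes (R)-C2 bearing nitrogen and the (S)-C2 of the octahydroindole becomes (R)-C3 bearing oxygen, so the syn amino alcohol is relayed stereospecifically into the cis C2-methyl/C3-oxygen pair while C4a, C5 and C8a are untouched. The step needs attack at the ring carbon and not at the exocyclic carbon, and this is secured by reversibility, since both trifluoroacetates re-ionise on heating and the mixture should drain to the six-membered ester, which NaOH then cleaves to 23.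

Step 10
Reactants: 24 (E)-hex-2-enal; 25 malonic acid
Product: 26 (2E,4E)-octa-2,4-dienoic acid
Conditions: pyridine, piperidine (cat.), 90 °C
Reagents that add atoms: none
Why: The Doebner modification of the Knoevenagel condensation, with decarboxylation, should give the new double bond as (E) and leave the (E)-alkene of the enal untouched.

Step 11
Reactants: 23 ring-expanded amino alcohol from step 9; 26 (2E,4E)-octa-2,4-dienoic acid
Product: 28 (2R,3R,4aS,5S,8aR)-1-benzyl-5-[(R)-5-(tert-butyldimethylsilyloxy)octyl]-2-methyldecahydroquinolin-3-yl (2E,4E)-octa-2,4-dienoate, via mixed anhydride 27 (not isolated)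
Conditions: 26, 2,4,6-trichlorobenzoyl chloride, Et3N, THF, rt; then 23, DMAP, toluene, 40 °C
Reagents that add atoms: none
Why: Yamaguchi esterification through the mixed anhydride acylates the hindered secondary C3 alcohol under basic conditions that the tertiary amine and the silyl ether tolerate, with no stereocentre involved.

Step 12
Reactants: 28 N-benzyl dienoate from step 11
Product: 30 CNP0186076.5 [(2R,3R,4aS,5S,8aR)-5-[(R)-5-hydroxyoctyl]-2-methyldecahydroquinolin-3-yl (2E,4E)-octa-2,4-dienoate], via 1-chloroethyl carbamate 29 (not isolated)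
Conditions: ClCO2CH(Cl)CH3, 1,8-bis(dimethylamino)naphthalene (cat.), ClCH2CH2Cl, 80 °C; evaporate; HCl (1.25 M in MeOH), 50 °C; aq NaHCO3
Reagents that add atoms: none
Why: von Braun-type N-debenzylation with 1-chloroethyl chloroformate (chloride attacks the benzylic carbon of the acylammonium ion) and methanolysis of the carbamate should free the secondary amine without reducing the dienoate, and the HCl/MeOH stage removes the TBS ether in the same flask.

Compound list
1 | (R)-2-propyloxirane | CCC[C@@H]1CO1 | starting material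
2 | allylmagnesium bromide | C=CC[Mg]Br | starting material
3 | (R)-oct-1-en-5-ol | C=CCC[C@H](O)CCC | intermediate
4 | (R)-tert-butyldimethyl(oct-1-en-5-yloxy)silane | C=CCC[C@H](O[Si](C)(C)C(C)(C)C)CCC | intermediate
5 | cyclohex-2-en-1-one | O=C1C=CCCC1 | starting material
6 | chlorobis(cyclopentadienyl)[(R)-5-(tert-butyldimethylsilyloxy)octyl]zirconium | Cl[Zr+2]CCCC[C@H](O[Si](C)(C)C(C)(C)C)CCC.c1cc[cH-]c1.c1cc[cH-]c1 | intermediate (not isolated)
7 | tert-butyldimethyl{[(R)-8-[(S)-3-(trimethylsilyloxy)cyclohex-2-en-1-yl]octan-4-yl]oxy}silane | C[Si](C)(C)OC1=C[C@@H](CCCC[C@H](O[Si](C)(C)C(C)(C)C)CCC)CCC1 | intermediate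
8 | ethyl bromoacetate | CCOC(=O)CBr | starting material
9 | lithium (S)-3-[(R)-5-(tert-butyldimethylsilyloxy)octyl]cyclohex-1-en-1-olate | [Li+].[O-]C1=C[C@@H](CCCC[C@H](O[Si](C)(C)C(C)(C)C)CCC)CCC1 | intermediate (not isolated)
10 | ethyl 2-[(1R,2S)-2-[(R)-5-(tert-butyldimethylsilyloxy)octyl]-6-oxocyclohexyl]acetate | CCOC(=O)C[C@H]1C(=O)CCC[C@@H]1CCCC[C@H](O[Si](C)(C)C(C)(C)C)CCC | intermediate
11 | benzylamine | NCc1ccccc1 | starting material
12 | (S)-1-benzyl-4-[(R)-5-(tert-butyldimethylsilyloxy)octyl]-1,3,4,5,6,7-hexahydro-2H-indol-2-one | O=C1CC2=C(CCC[C@@H]2CCCC[C@H](O[Si](C)(C)C(C)(C)C)CCC)N1Cc1ccccc1 | intermediate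
13 | (3aS,4S,7aR)-1-benzyl-4-[(R)-5-(tert-butyldimethylsilyloxy)octyl]octahydro-2H-indol-2-one | O=C1C[C@H]2[C@@H](CCCC[C@H](O[Si](C)(C)C(C)(C)C)CCC)CCC[C@H]2N1Cc1ccccc1 | intermediate
14 | ethyl vinyl ether | C=COCC | starting material
15 | (1-ethoxyvinyl)magnesium bromide | C=C(OCC)[Mg]Br | intermediate (not isolated)
16 | (3aS,4S,7aR)-1-benzyl-4-[(R)-5-(tert-butyldimethylsilyloxy)octyl]-2-(1,1,3,3-tetramethyldisiloxanyloxy)octahydro-1H-indole (both C2 epimers) | C[SiH](C)O[Si](C)(C)OC1C[C@H]2[C@@H](CCCC[C@H](O[Si](C)(C)C(C)(C)C)CCC)CCC[C@H]2N1Cc1ccccc1 | intermediate (not isolated)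
17 | (2S,3aS,4S,7aR)-1-benzyl-4-[(R)-5-(tert-butyldimethylsilyloxy)octyl]-2-(1-ethoxyvinyl)octahydro-1H-indole | C=C(OCC)[C@@H]1C[C@H]2[C@@H](CCCC[C@H](O[Si](C)(C)C(C)(C)C)CCC)CCC[C@H]2N1Cc1ccccc1 | intermediate (not isolated)
18 | 1-[(2S,3aS,4S,7aR)-1-benzyl-4-[(R)-5-(tert-butyldimethylsilyloxy)octyl]octahydro-1H-indol-2-yl]ethan-1-one | CC(=O)[C@@H]1C[C@H]2[C@@H](CCCC[C@H](O[Si](C)(C)C(C)(C)C)CCC)CCC[C@H]2N1Cc1ccccc1 | intermediate
19 | (S)-1-[(2S,3aS,4S,7aR)-1-benzyl-4-[(R)-5-(tert-butyldimethylsilyloxy)octyl]octahydro-1H-indol-2-yl]ethan-1-ol | C[C@H](O)[C@@H]1C[C@H]2[C@@H](CCCC[C@H](O[Si](C)(C)C(C)(C)C)CCC)CCC[C@H]2N1Cc1ccccc1 | intermediate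
20 | (S)-1-[(2S,3aS,4S,7aR)-1-benzyl-4-[(R)-5-(tert-butyldimethylsilyloxy)octyl]octahydro-1H-indol-2-yl]ethyl trifluoroacetate | C[C@H](OC(=O)C(F)(F)F)[C@@H]1C[C@H]2[C@@H](CCCC[C@H](O[Si](C)(C)C(C)(C)C)CCC)CCC[C@H]2N1Cc1ccccc1 | intermediate (not isolated)
21 | fused aziridinium ion (1-azoniabicyclo[3.1.0]hexane annulated to the cyclohexane ring, N-benzyl, methyl on the three-membered ring) as its trifluoroacetate | C[C@@H]1[C@@H]2C[C@H]3[C@@H](CCCC[C@H](O[Si](C)(C)C(C)(C)C)CCC)CCC[C@H]3[N@+]12Cc1ccccc1.[O-]C(=O)C(F)(F)F | intermediate (not isolated)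
22 | (2R,3R,4aS,5S,8aR)-1-benzyl-5-[(R)-5-(tert-butyldimethylsilyloxy)octyl]-2-methyldecahydroquinolin-3-yl trifluoroacetate | FC(F)(F)C(=O)O[C@@H]1C[C@H]2[C@@H](CCCC[C@H](O[Si](C)(C)C(C)(C)C)CCC)CCC[C@H]2N(Cc3ccccc3)[C@@H]1C | intermediate (not isolated)
23 | (2R,3R,4aS,5S,8aR)-1-benzyl-5-[(R)-5-(tert-butyldimethylsilyloxy)octyl]-2-methyldecahydroquinolin-3-ol | O[C@@H]1C[C@H]2[C@@H](CCCC[C@H](O[Si](C)(C)C(C)(C)C)CCC)CCC[C@H]2N(Cc3ccccc3)[C@@H]1C | intermediate
24 | (E)-hex-2-enal | CCC/C=C/C=O | starting material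
25 | malonic acid | OC(=O)CC(=O)O | starting material
26 | (2E,4E)-octa-2,4-dienoic acid | CCC/C=C/C=C/C(=O)O | intermediate
27 | (2E,4E)-octa-2,4-dienoic 2,4,6-trichlorobenzoic anhydride | CCC/C=C/C=C/C(=O)OC(=O)c1c(Cl)cc(Cl)cc1Cl | intermediate (not isolated)
28 | (2R,3R,4aS,5S,8aR)-1-benzyl-5-[(R)-5-(tert-butyldimethylsilyloxy)octyl]-2-methyldecahydroquinolin-3-yl (2E,4E)-octa-2,4-dienoate | CCC/C=C/C=C/C(=O)O[C@@H]1C[C@H]2[C@@H](CCCC[C@H](O[Si](C)(C)C(C)(C)C)CCC)CCC[C@H]2N(Cc3ccccc3)[C@@H]1C | intermediate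
29 | 1-chloroethyl (2R,3R,4aS,5S,8aR)-5-[(R)-5-(tert-butyldimethylsilyloxy)octyl]-2-methyl-3-[(2E,4E)-octa-2,4-dienoyloxy]octahydroquinoline-1(2H)-carboxylate (both epimers at the chloroethyl carbon) | CCC/C=C/C=C/C(=O)O[C@@H]1C[C@H]2[C@@H](CCCC[C@H](O[Si](C)(C)C(C)(C)C)CCC)CCC[C@H]2N(C(=O)OC(C)Cl)[C@@H]1C | intermediate (not isolated)
30 | CNP0186076.5, (2R,3R,4aS,5S,8aR)-5-[(R)-5-hydroxyoctyl]-2-methyldecahydroquinolin-3-yl (2E,4E)-octa-2,4-dienoate | CCC/C=C/C=C/C(=O)O[C@@H]1C[C@H]2[C@@H](CCCC[C@H](O)CCC)CCC[C@H]2N[C@@H]1C | target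

Total step count: 12. Longest linear sequence: 11 (steps 1 to 9, 11 and 12; step 10 is a one-step side branch).

Steps most likely to fail

Step 6. The enamide may equilibrate to its less substituted Δ7(7a) double-bond isomer and be reduced through it, in which case C3a would keep the trans relation to the side chain left by the alkylation and the all-cis relay would be lost. The fallback sets out from keto ester 10 and comes back at lactam 13; it fixes the ring-fusion double bond in an enol lactone and brings nitrogen in afterwards by double inversion. Hydrolysis of 10 with LiOH gives 2-[(1R,2S)-2-[(R)-5-(tert-butyldimethylsilyloxy)octyl]-6-oxocyclohexyl]acetic acid F1. Ac2O with NaOAc closes the tetrasubstituted enol lactone (S)-4-[(R)-5-(tert-butyldimethylsilyloxy)octyl]-4,5,6,7-tetrahydrobenzofuran-2(3H)-one F2. Hydrogenation over Rh/Al2O3 from the face opposite the side chain should give the all-cis lactone (3aS,4S,7aR)-4-[(R)-5-(tert-butyldimethylsilyloxy)octyl]hexahydrobenzofuran-2(3H)-one F3. Benzylamine with AlMe3 opens it to N-benzyl-2-[(1S,2S,6R)-2-[(R)-5-(tert-butyldimethylsilyloxy)octyl]-6-hydroxycyclohexyl]acetamide F4. An Appel reaction (CBr4, PPh3) inverts the carbinol carbon to N-benzyl-2-[(1S,2S,6S)-2-bromo-6-[(R)-5-(tert-butyldimethylsilyloxy)octyl]cyclohexyl]acetamide F5. NaH in DMF then closes the lactam by a second SN2 inversion at the same carbon, which restores the cis ring fusion of 13.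

Step 7. The hindered α-alkoxyvinyl Grignard reagent may fail to add to the iminium ion, or the silyl acetal may collapse to the unreactive enamine, so that no C–C bond forms at C2. The fallback sets out from lactam 13 and comes back at ketone 18; it keeps the hydrosilylation but uses a small copper acetylide as the carbon nucleophile and unmasks the ketone later. Treatment of 13 with IrCl(CO)(PPh3)2 and (Me2SiH)2O, then CuBr (cat.) and ethynyltrimethylsilane, should give by exo attack (2S,3aS,4S,7aR)-1-benzyl-4-[(R)-5-(tert-butyldimethylsilyloxy)octyl]-2-[(trimethylsilyl)ethynyl]octahydro-1H-indole F6. K2CO3 in MeOH gives (2S,3aS,4S,7aR)-1-benzyl-4-[(R)-5-(tert-butyldimethylsilyloxy)octyl]-2-ethynyloctahydro-1H-indole F7. Markovnikov hydration of the terminal alkyne (Ph3PAuNTf2 cat., MsOH, aq MeOH) then gives 18.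

Step 12. Acylation of the hindered tertiary amine by the chloroformate may be slow, and the HCl/MeOH stage may start to methanolyse the dienoate, so that the ester is lost during deprotection. The fallback sets out from amino alcohol 23 and comes back at target 30; it removes the benzyl group before the diene is present and ends with an acid-only deprotection. Hydrogenolysis of 23 (H2, Pd(OH)2/C, EtOH) in the presence of Boc2O gives tert-butyl (2R,3R,4aS,5S,8aR)-5-[(R)-5-(tert-butyldimethylsilyloxy)octyl]-3-hydroxy-2-methyloctahydroquinoline-1(2H)-carboxylate F8. Yamaguchi esterification with 26 gives tert-butyl (2R,3R,4aS,5S,8aR)-5-[(R)-5-(tert-butyldimethylsilyloxy)octyl]-2-methyl-3-[(2E,4E)-octa-2,4-dienoyloxy]octahydroquinoline-1(2H)-carboxylate F9. CF3CO2H in wet CH2Cl2 followed by aq NaHCO3 removes the Boc and TBS groups and gives 30.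

Further compounds
F1 | step 6 | 2-[(1R,2S)-2-[(R)-5-(tert-butyldimethylsilyloxy)octyl]-6-oxocyclohexyl]acetic acid | OC(=O)C[C@H]1C(=O)CCC[C@@H]1CCCC[C@H](O[Si](C)(C)C(C)(C)C)CCC
F2 | step 6 | (S)-4-[(R)-5-(tert-butyldimethylsilyloxy)octyl]-4,5,6,7-tetrahydrobenzofuran-2(3H)-one | O=C1CC2=C(CCC[C@@H]2CCCC[C@H](O[Si](C)(C)C(C)(C)C)CCC)O1
F3 | step 6 | (3aS,4S,7aR)-4-[(R)-5-(tert-butyldimethylsilyloxy)octyl]hexahydrobenzofuran-2(3H)-one | O=C1C[C@H]2[C@@H](CCCC[C@H](O[Si](C)(C)C(C)(C)C)CCC)CCC[C@H]2O1
F4 | step 6 | N-benzyl-2-[(1S,2S,6R)-2-[(R)-5-(tert-butyldimethylsilyloxy)octyl]-6-hydroxycyclohexyl]acetamide | O=C(C[C@H]1[C@@H](CCCC[C@H](O[Si](C)(C)C(C)(C)C)CCC)CCC[C@H]1O)NCc1ccccc1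
F5 | step 6 | N-benzyl-2-[(1S,2S,6S)-2-bromo-6-[(R)-5-(tert-butyldimethylsilyloxy)octyl]cyclohexyl]acetamide | O=C(C[C@H]1[C@@H](CCCC[C@H](O[Si](C)(C)C(C)(C)C)CCC)CCC[C@@H]1Br)NCc1ccccc1
F6 | step 7 | (2S,3aS,4S,7aR)-1-benzyl-4-[(R)-5-(tert-butyldimethylsilyloxy)octyl]-2-[(trimethylsilyl)ethynyl]octahydro-1H-indole | C[Si](C)(C)C#C[C@@H]1C[C@H]2[C@@H](CCCC[C@H](O[Si](C)(C)C(C)(C)C)CCC)CCC[C@H]2N1Cc1ccccc1
F7 | step 7 | (2S,3aS,4S,7aR)-1-benzyl-4-[(R)-5-(tert-butyldimethylsilyloxy)octyl]-2-ethynyloctahydro-1H-indole | C#C[C@@H]1C[C@H]2[C@@H](CCCC[C@H](O[Si](C)(C)C(C)(C)C)CCC)CCC[C@H]2N1Cc1ccccc1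
F8 | step 12 | tert-butyl (2R,3R,4aS,5S,8aR)-5-[(R)-5-(tert-butyldimethylsilyloxy)octyl]-3-hydroxy-2-methyloctahydroquinoline-1(2H)-carboxylate | O[C@@H]1C[C@H]2[C@@H](CCCC[C@H](O[Si](C)(C)C(C)(C)C)CCC)CCC[C@H]2N(C(=O)OC(C)(C)C)[C@@H]1C
F9 | step 12 | tert-butyl (2R,3R,4aS,5S,8aR)-5-[(R)-5-(tert-butyldimethylsilyloxy)octyl]-2-methyl-3-[(2E,4E)-octa-2,4-dienoyloxy]octahydroquinoline-1(2H)-carboxylate | CCC/C=C/C=C/C(=O)O[C@@H]1C[C@H]2[C@@H](CCCC[C@H](O[Si](C)(C)C(C)(C)C)CCC)CCC[C@H]2N(C(=O)OC(C)(C)C)[C@@H]1C
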